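**Plan**

1. Retrosynthesis: after removal of five benzyl ethers, ring C'' of the flavone half is cut at C4a''–C4'', C4''–C3'' and O1''–C2'', giving an ortho-iodophenol, CO and an aryl acetylene. The biaryl bond C6–C8'' is then cut to a 6-iodonaringenin ether and a phloroglucinol-derived boronate.
2. Enabling feature: C4'' is a single carbonyl carbon between C4a'' of ring A'' and the two-carbon unit C3''–C2'' that carries ring B''. O1'' sits on C8a'', the carbon between C4a'' and the biaryl carbon C8''. An iodine on C4a'' beside a free OH on C8a'' therefore maps CO and a 4-oxygenated phenylacetylene onto ring C''.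
3. Forward order: rings A, B and C arrive with naringenin. The sequence is 7,4'-di-O-benzylation, iodination at C6, Suzuki coupling (C6–C8''), release of the one MOM-masked phenol, iodination beside it, closure of ring C'' (the only ring made), and hydrogenolysis.
4. Stereochemistry: C2 comes from (2S)-naringenin and no stereocentre is created. It is guarded by capping the 4'-OH under neutral conditions, by leaving the chelated 5-OH free, and by avoiding strong base.
5. Protecting groups: benzyl is the permanent group throughout. A single MOM ether directs the lithiation for the boronate and marks the oxygen that becomes O1''.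

Key step: step 8

Assumption: the target formula fixes only C2; the hindered C6–C8'' axis is not specified and is not controlled here.
Assumption: enantiopure (2S)-naringenin, 3,5-bis(benzyloxy)phenol and 1-(benzyloxy)-4-ethynylbenzene are taken as commercial.
Remark: the chelated 5-OH is carried unprotected, because its alkylation needs base strong enough to open the flavanone ring and erode C2.

**Route**

Step 1
Reactants: 1 (2S)-naringenin
Product: 3 (2S)-7,4'-di-O-benzylnaringenin, via 7-O-benzylnaringenin 2 (not isolated)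
Conditions: BnOH (2.3 equiv), PPh3, DIAD, THF, 0 °C → rt
Reagents that add atoms: benzyl alcohol, OCc1ccccc1
Why: Mitsunobu etherification takes the two acidic phenols (7-OH first, then 4'-OH) under neutral conditions, leaves the chelated 5-OH alone and avoids a long-lived 4'-phenoxide, which could open the pyranone ring through a quinone methide and erode C2.

Step 2
Reactants: 3 (2S)-7,4'-di-O-benzylnaringenin
Product: 4 (2S)-7,4'-di-O-benzyl-6-iodonaringenin
Conditions: BnMe3N·ICl2 (1.05 equiv), CaCO3, CH2Cl2/MeOH, rt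
Reagents that add atoms: benzyltrimethylammonium dichloroiodate, C[N+](C)(C)Cc1ccccc1.Cl[I-]Cl
Why: Buffered electrophilic aromatic iodination with dichloroiodate should go ortho to the chelated 5-OH (C6) and not to C8, the regiochemistry known for 5-hydroxy-7-alkoxy flavonoids, while the aryl benzyl ethers are not activated enough to react.

Step 3
Reactants: 5 3,5-bis(benzyloxy)phenol
Product: 6 1,3-bis(benzyloxy)-5-(methoxymethoxy)benzene
Conditions: MOMCl, iPr2NEt, CH2Cl2, 0 °C → rt
Reagents that add atoms: chloromethyl methyl ether, COCCl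
Why: O-alkylation of the phenol with MOMCl and an amine base installs the only acid-labile ether of the route, which also serves as the directing group for step 4.

Step 4
Reactants: 6 1,3-bis(benzyloxy)-5-(methoxymethoxy)benzene
Product: 8 2-[2,4-bis(benzyloxy)-6-(methoxymethoxy)phenyl]-4,4,5,5-tetramethyl-1,3,2-dioxaborolane, via aryllithium 7 (not isolated)
Conditions: n-BuLi (1.1 equiv), THF, 0 °C; iPrOBpin, −78 °C → rt; H2O
Reagents that add atoms: 2-isopropoxy-4,4,5,5-tetramethyl-1,3,2-dioxaborolane, CC(C)OB1OC(C)(C)C(C)(C)O1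
Why: In this directed ortho-metalation the chelating OMOM group, reinforced by the neighbouring OBn, should steer n-BuLi to one of the two equivalent positions between OMOM and OBn and not to the carbon between the two benzyl ethers, and the aryllithium is trapped by the borate ester.

Step 5
Reactants: 4 (2S)-7,4'-di-O-benzyl-6-iodonaringenin; 8 the pinacol boronate (1.5 equiv)
Product: 9 (2S)-7-(benzyloxy)-2-[4-(benzyloxy)phenyl]-6-[2,4-bis(benzyloxy)-6-(methoxymethoxy)phenyl]-5-hydroxychroman-4-one
Conditions: Pd(OAc)2 (5 mol %), SPhos (10 mol %), K3PO4, toluene/H2O, 80 °C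
Reagents that add atoms: none
Why: Suzuki–Miyaura coupling with a bulky, electron-rich biarylphosphine is the established way to tetra-ortho-oxygenated biaryls, an aryl iodide with a free ortho-phenol is a competent partner, and the potassium 5-phenoxide formed under the conditions disfavours C3 enolisation and thus ring-opening at C2.

Step 6
Reactants: 9 the MOM-protected biaryl
Product: 10 (2S)-7-(benzyloxy)-2-[4-(benzyloxy)phenyl]-6-[2,4-bis(benzyloxy)-6-hydroxyphenyl]-5-hydroxychroman-4-one
Conditions: HCl (3 M aq.), MeOH/THF, 45 °C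
Reagents that add atoms: none
Why: Acid-catalysed acetal methanolysis removes the single MOM ether, while benzyl ethers, the ketone and the C2 stereocentre are not affected by dilute acid.

Step 7
Reactants: 10 the biaryl phenol
Product: 11 (2S)-7-(benzyloxy)-2-[4-(benzyloxy)phenyl]-6-[4,6-bis(benzyloxy)-2-hydroxy-3-iodophenyl]-5-hydroxychroman-4-one
Conditions: BnMe3N·ICl2 (1.0 equiv), CaCO3, CH2Cl2/MeOH, −20 → 0 °C
Reagents that add atoms: benzyltrimethylammonium dichloroiodate, C[N+](C)(C)Cc1ccccc1.Cl[I-]Cl
Why: Electrophilic iodination should take place on the dialkoxyphenol ring, by far the most electron-rich one, at the position flanked by OH and OBn in preference to the more hindered carbon between the two benzyloxy groups, as in the halogenation of 3,5-dialkoxyphenols, and one equivalent at low temperature limits a second iodination and spares C8 of the carbonyl-deactivated ring.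

Step 8
Reactants: 11 the ortho-iodophenol; 12 1-(benzyloxy)-4-ethynylbenzene (1.5 equiv)
Product: 15 (2S)-penta-O-benzyl biflavonoid, 5,7-bis(benzyloxy)-8-{(2S)-7-(benzyloxy)-2-[4-(benzyloxy)phenyl]-5-hydroxy-4-oxochroman-6-yl}-2-[4-(benzyloxy)phenyl]-4H-chromen-4-one, via ynone 13 (not isolated), via enaminone 14 (not isolated)
Conditions: PdCl2(PPh3)2 (5 mol %), CO (10 bar), Et2NH/THF, 80 °C, autoclave
Reagents that add atoms: carbon monoxide, [C-]#[O+]
Why: PdCl2(PPh3)2 is reduced in the amine to zerovalent palladium, which adds oxidatively to the C4a''–I bond of 11; CO inserts to give a divalent acyl-palladium iodide, the alkyne 12 is transferred to palladium with the help of the amine, and reductive elimination forms C4a''–C4'' and C4''–C3'' in ynone 13. Diethylamine then adds to C2'' of 13 to give enaminone 14, and the neighbouring C8a''–OH displaces the amine by addition–elimination, which forms O1''–C2'' and closes ring C'' in a 6-endo mode (6-endo-dig with respect to the ynone). The closest known reaction type is the palladium-catalysed carbonylative coupling and cyclisation of ortho-iodophenols with terminal aryl acetylenes in diethylamine, which gives flavones. No stereocentre is formed; C2 is a spectator whose retention relies on the moderate temperature and on the chelated 5-OH, which lowers the acidity at C3. The 8''-linkage is fixed because the only hydroxyl ortho to the new acyl group is the one on C8a'', the C5'' oxygen being benzylated and the flavanone 5-OH lying on the other ring; flavone over aurone is secured by the secondary amine, which turns the ynone into the enaminone before a 5-exo closure can occur, and CO pressure with a copper-free catalyst and an excess of alkyne holds back direct alkynylation and amide formation.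

Step 9
Reactants: 15 the penta-O-benzyl biflavonoid
Product: 16 (2S)-2,3-dihydro-6,8''-biapigenin, i.e. (2S)-naringenin-(6→8'')-apigenin, the target
Conditions: H2 (1 atm), Pd/C (10 wt % Pd on carbon), THF/MeOH, rt
Reagents that add atoms: none
Why: Hydrogenolysis of the five aryl benzyl ethers over Pd/C at atmospheric pressure is expected to be faster than reduction of the pyrone C2''=C3'' bond or of the ketones, and the neutral medium leaves C2 untouched.

**Compound list**

1 | (2S)-naringenin, (2S)-5,7-dihydroxy-2-(4-hydroxyphenyl)chroman-4-one | O=C1C[C@@H](c2ccc(O)cc2)Oc2cc(O)cc(O)c21 | starting material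
2 | (2S)-7-O-benzylnaringenin, (2S)-7-(benzyloxy)-5-hydroxy-2-(4-hydroxyphenyl)chroman-4-one | O=C1C[C@@H](c2ccc(O)cc2)Oc2cc(OCc3ccccc3)cc(O)c21 | intermediate (not isolated)
3 | (2S)-7,4'-di-O-benzylnaringenin, (2S)-7-(benzyloxy)-2-[4-(benzyloxy)phenyl]-5-hydroxychroman-4-one | O=C1C[C@@H](c2ccc(OCc3ccccc3)cc2)Oc2cc(OCc3ccccc3)cc(O)c21 | intermediate
4 | (2S)-7,4'-di-O-benzyl-6-iodonaringenin, (2S)-7-(benzyloxy)-2-[4-(benzyloxy)phenyl]-5-hydroxy-6-iodochroman-4-one | O=C1C[C@@H](c2ccc(OCc3ccccc3)cc2)Oc2cc(OCc3ccccc3)c(I)c(O)c21 | intermediate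
5 | 3,5-bis(benzyloxy)phenol | Oc1cc(OCc2ccccc2)cc(OCc2ccccc2)c1 | starting material
6 | 1,3-bis(benzyloxy)-5-(methoxymethoxy)benzene | COCOc1cc(OCc2ccccc2)cc(OCc2ccccc2)c1 | intermediate
7 | [2,4-bis(benzyloxy)-6-(methoxymethoxy)phenyl]lithium | [Li]c1c(OCOC)cc(OCc2ccccc2)cc1OCc1ccccc1 | intermediate (not isolated)
8 | 2-[2,4-bis(benzyloxy)-6-(methoxymethoxy)phenyl]-4,4,5,5-tetramethyl-1,3,2-dioxaborolane | CC1(C)OB(c2c(OCOC)cc(OCc3ccccc3)cc2OCc2ccccc2)OC1(C)C | intermediate
9 | (2S)-7-(benzyloxy)-2-[4-(benzyloxy)phenyl]-6-[2,4-bis(benzyloxy)-6-(methoxymethoxy)phenyl]-5-hydroxychroman-4-one | O=C1C[C@@H](c2ccc(OCc3ccccc3)cc2)Oc2cc(OCc3ccccc3)c(-c3c(OCOC)cc(OCc4ccccc4)cc3OCc3ccccc3)c(O)c21 | intermediate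
10 | (2S)-7-(benzyloxy)-2-[4-(benzyloxy)phenyl]-6-[2,4-bis(benzyloxy)-6-hydroxyphenyl]-5-hydroxychroman-4-one | O=C1C[C@@H](c2ccc(OCc3ccccc3)cc2)Oc2cc(OCc3ccccc3)c(-c3c(O)cc(OCc4ccccc4)cc3OCc3ccccc3)c(O)c21 | intermediate
11 | (2S)-7-(benzyloxy)-2-[4-(benzyloxy)phenyl]-6-[4,6-bis(benzyloxy)-2-hydroxy-3-iodophenyl]-5-hydroxychroman-4-one | O=C1C[C@@H](c2ccc(OCc3ccccc3)cc2)Oc2cc(OCc3ccccc3)c(-c3c(O)c(I)c(OCc4ccccc4)cc3OCc3ccccc3)c(O)c21 | intermediate
12 | 1-(benzyloxy)-4-ethynylbenzene | C#Cc1ccc(OCc2ccccc2)cc1 | starting material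
13 | ynone, (2S)-7-(benzyloxy)-2-[4-(benzyloxy)phenyl]-6-{4,6-bis(benzyloxy)-3-[3-(4-(benzyloxy)phenyl)prop-2-ynoyl]-2-hydroxyphenyl}-5-hydroxychroman-4-one | O=C1C[C@@H](c2ccc(OCc3ccccc3)cc2)Oc2cc(OCc3ccccc3)c(-c3c(O)c(C(=O)C#Cc4ccc(OCc5ccccc5)cc4)c(OCc4ccccc4)cc3OCc3ccccc3)c(O)c21 | intermediate (not isolated)
14 | enaminone, the (E)-3-(diethylamino)-3-[4-(benzyloxy)phenyl]prop-2-enoyl analogue of 13 (alkene geometry drawn as E, immaterial for the closure) | O=C1C[C@@H](c2ccc(OCc3ccccc3)cc2)Oc2cc(OCc3ccccc3)c(-c3c(O)c(C(=O)/C=C(/N(CC)CC)c4ccc(OCc5ccccc5)cc4)c(OCc4ccccc4)cc3OCc3ccccc3)c(O)c21 | intermediate (not isolated)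
15 | 5,7-bis(benzyloxy)-8-{(2S)-7-(benzyloxy)-2-[4-(benzyloxy)phenyl]-5-hydroxy-4-oxochroman-6-yl}-2-[4-(benzyloxy)phenyl]-4H-chromen-4-one | O=C1C[C@@H](c2ccc(OCc3ccccc3)cc2)Oc2cc(OCc3ccccc3)c(-c3c(OCc4ccccc4)cc(OCc4ccccc4)c4c(=O)cc(-c5ccc(OCc6ccccc6)cc5)oc34)c(O)c21 | intermediate
16 | (2S)-2,3-dihydro-6,8''-biapigenin, 8-[(2S)-5,7-dihydroxy-2-(4-hydroxyphenyl)-4-oxochroman-6-yl]-5,7-dihydroxy-2-(4-hydroxyphenyl)-4H-chromen-4-one | O=C1C[C@@H](c2ccc(O)cc2)Oc2cc(O)c(-c3c(O)cc(O)c4c(=O)cc(-c5ccc(O)cc5)oc34)c(O)c21 | target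

**Step count**

Total: 9 steps. Longest linear sequence: 7 steps (1 → 3 → 4 → 9 → 10 → 11 → 15 → 16; the branch from 5 through 6 and 8 is equally long).

**Three steps most likely to fail**

Step 5 (biaryl coupling). Transmetalation and reductive elimination at the tetra-ortho-oxygenated axis may be slow, so that protodeboronation of the 2,6-dialkoxyaryl boronate and hydrodeiodination of the iodide overtake the coupling. The fallback is a Negishi coupling that sets out from 6. The aryllithium 7 is generated as in step 4 and transmetalated with ZnCl2 to [2,4-bis(benzyloxy)-6-(methoxymethoxy)phenyl]zinc chloride F1. This is added slowly to iodide 4 with Pd2(dba)3 and RuPhos in THF at 60 °C, so that cross-coupling outpaces protonation of the zinc reagent by the chelated 5-OH. The fallback comes back to the route at 9.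

Step 8 (carbonylative annulation). Oxidative addition and CO uptake at the doubly ortho-substituted, electron-rich C–I bond may be slow, which would let attack of diethylamine on the acyl-palladium or CO-free alkynylation take over. Warm amine may also open the flavanone ring reversibly and erode C2. The fallback separates C–C bond formation from ring closure and runs near room temperature; it sets out from 11. Both phenols are acetylated (Ac2O, pyridine, DMAP) to the diacetate of 11 F2. Carbonylative Sonogashira coupling with 12 (PdCl2(PPh3)2, Et3N, CO 1 atm, THF, 40 °C) should give the ynone diacetate F3. Et2NH in EtOH at rt then cleaves both acetates and takes the liberated 13 through 14 to the flavone. The fallback comes back to the route at 15.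

Step 7 (iodination beside the free phenol). Substitution para to the hydroxyl (the carbon between the two benzyloxy groups) or a second iodination may compete. The fallback fixes the site before the biaryl is made, by carrying a silyl group as a placeholder for iodine; it sets out from 6. Aryllithium 7 is quenched with Me3SiCl to [2,4-bis(benzyloxy)-6-(methoxymethoxy)phenyl]trimethylsilane F4. A second MOM-directed lithiation at the remaining position between OMOM and OBn, followed by iPrOBpin, gives the silylated pinacol boronate F5. Suzuki coupling with 4 under the conditions of step 5 gives the silylated biaryl F6. Ipso-iododesilylation with ICl (1.0 equiv, CH2Cl2, −78 °C) gives the iodo MOM ether F7, and HCl in MeOH/THF removes the MOM group. The fallback comes back to the route at 11.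

**Further compounds**

F1 | step 5 | [2,4-bis(benzyloxy)-6-(methoxymethoxy)phenyl]zinc chloride | Cl[Zn]c1c(OCOC)cc(OCc2ccccc2)cc1OCc1ccccc1
F2 | step 8 | diacetate of 11, (2S)-5-acetoxy-6-[2-acetoxy-4,6-bis(benzyloxy)-3-iodophenyl]-7-(benzyloxy)-2-[4-(benzyloxy)phenyl]chroman-4-one | O=C1C[C@@H](c2ccc(OCc3ccccc3)cc2)Oc2cc(OCc3ccccc3)c(-c3c(OC(C)=O)c(I)c(OCc4ccccc4)cc3OCc3ccccc3)c(OC(C)=O)c21
F3 | step 8 | ynone diacetate, diacetate of 13 | O=C1C[C@@H](c2ccc(OCc3ccccc3)cc2)Oc2cc(OCc3ccccc3)c(-c3c(OC(C)=O)c(C(=O)C#Cc4ccc(OCc5ccccc5)cc4)c(OCc4ccccc4)cc3OCc3ccccc3)c(OC(C)=O)c21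
F4 | step 7 | [2,4-bis(benzyloxy)-6-(methoxymethoxy)phenyl]trimethylsilane | C[Si](C)(C)c1c(OCOC)cc(OCc2ccccc2)cc1OCc1ccccc1
F5 | step 7 | 2-[4,6-bis(benzyloxy)-2-(methoxymethoxy)-3-(trimethylsilyl)phenyl]-4,4,5,5-tetramethyl-1,3,2-dioxaborolane | CC1(C)OB(c2c(OCOC)c([Si](C)(C)C)c(OCc3ccccc3)cc2OCc2ccccc2)OC1(C)C
F6 | step 7 | (2S)-7-(benzyloxy)-2-[4-(benzyloxy)phenyl]-6-[4,6-bis(benzyloxy)-2-(methoxymethoxy)-3-(trimethylsilyl)phenyl]-5-hydroxychroman-4-one | O=C1C[C@@H](c2ccc(OCc3ccccc3)cc2)Oc2cc(OCc3ccccc3)c(-c3c(OCOC)c([Si](C)(C)C)c(OCc4ccccc4)cc3OCc3ccccc3)c(O)c21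
F7 | step 7 | (2S)-7-(benzyloxy)-2-[4-(benzyloxy)phenyl]-6-[4,6-bis(benzyloxy)-3-iodo-2-(methoxymethoxy)phenyl]-5-hydroxychroman-4-one | O=C1C[C@@H](c2ccc(OCc3ccccc3)cc2)Oc2cc(OCc3ccccc3)c(-c3c(OCOC)c(I)c(OCc4ccccc4)cc3OCc3ccccc3)c(O)c21
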